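**Retrosynthetic overview**
1. Labels: ring A is the benzene ring and ring B the five-membered lactone of the phthalide. The chain runs from C1 (OCH2) to C11 (C–OAc), so the alkenes are C2=C3 and C6=C7.
2. The last operation joins three components in one flask. C3–C4 and C3–CH3 are both cut back to a C3 gem-dichloride. This leaves the 3,3-dichloroallyl ether of the complete, unprotected phthalide, a C4–C11 homoallyl-9-BBN reagent made in situ from a terminal 1,3-diene, and Zn(CH3)2.
3. Enabling feature: C3 is a fully substituted sp2 carbon, and its neighbour C2 carries only H and the C1H2–O–C5(ring A) group. In the CCl2 precursor the C–Cl bond trans to C1 is open and the cis one is shielded, so the order of two cross-couplings sets the 2E geometry without a preformed stereodefined alkenyl halide.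
4. Aryl half: ring A is bought as methyl 3,4-dihydroxy-5-methoxybenzoate and the OH para to the ester is alkylated selectively. Ring B, the only ring formed in the route, is then closed by ortho-hydroxymethylation next to the remaining OH and lactonisation.
5. Chain half: the 6E alkene is bought with geranyl acetate. The distal alkene is hydrated by way of its epoxide, the allylic alcohol terminus becomes a vinyl group (oxidation, Wittig), and the tertiary alcohol is acetylated before the union.

Key step: step 8

Remark: 1, 2 and 5 are taken as commercial, and geranyl acetate is taken as the pure E isomer, since it is the source of the 6E alkene.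

**Step 1**
Reactants: 1 methyl 3,4-dihydroxy-5-methoxybenzoate; 2 1,1,3-trichloroprop-1-ene
Product: 3 methyl 4-[(3,3-dichloroprop-2-en-1-yl)oxy]-3-hydroxy-5-methoxybenzoate
Conditions: KHCO3, KI (cat.), DMF, argon, 40 °C
Reagents that add atoms: none
Why: In this Williamson ether synthesis the weak base ionises only the more acidic 4-OH (para to the ester), which displaces the allylic chloride of 2 by SN2, while the 3-OH and the two vinylic chlorides stay untouched.

**Step 2**
Reactants: 3 methyl 4-[(3,3-dichloroprop-2-en-1-yl)oxy]-3-hydroxy-5-methoxybenzoate
Product: 4 5-[(3,3-dichloroprop-2-en-1-yl)oxy]-4-hydroxy-6-methoxyisobenzofuran-1(3H)-one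
Conditions: MgCl2, Et3N, (CH2O)n, MeCN, reflux; 1 M HCl work-up
Reagents that add atoms: paraformaldehyde (reacts as formaldehyde), C=O
Why: In this magnesium-phenoxide-mediated ortho-hydroxymethylation (the first stage of the Casnati–Skattebøl reaction) formaldehyde is delivered within the chelate to the only free position ortho to the OH, and the benzylic magnesium alkoxide should close ring B at once by 5-exo-trig transesterification on the flanking ester before it can be oxidised to the aldehyde.

**Step 3**
Reactants: 5 geranyl acetate, (E)-3,7-dimethylocta-2,6-dien-1-yl acetate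
Product: 6 (E)-6,7-epoxy-3,7-dimethyloct-2-en-1-yl acetate (racemic)
Conditions: mCPBA (1.0 equiv), CH2Cl2, 0 °C
Reagents that add atoms: mCPBA, O=C(OO)c1cccc(Cl)c1
Why: The Prilezhaev epoxidation takes the more electron-rich distal alkene because the 2,3-alkene is deactivated by the allylic acetate, and the new stereocentre, formed as a racemate, is erased in step 4.

**Step 4**
Reactants: 6 (E)-6,7-epoxy-3,7-dimethyloct-2-en-1-yl acetate
Product: 7 (E)-3,7-dimethyloct-2-ene-1,7-diol
Conditions: LiAlH4, THF, 0 to 23 °C; aqueous NaOH work-up
Reagents that add atoms: none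
Why: In this reductive epoxide opening hydride attacks the less hindered secondary carbon by SN2 to leave the tertiary alcohol, the acetate is cleaved in the same operation, and the unactivated trisubstituted alkene is not reduced.

**Step 5**
Reactants: 7 (E)-3,7-dimethyloct-2-ene-1,7-diol
Product: 8 (E)-7-hydroxy-3,7-dimethyloct-2-enal
Conditions: TEMPO (cat.), PhI(OAc)2, CH2Cl2, 23 °C
Reagents that add atoms: none
Why: The oxoammonium (TEMPO) oxidation takes only the primary allylic alcohol, cannot oxidise the tertiary alcohol, stops at the aldehyde, and is mild enough that the E-enal should not isomerise.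

**Step 6**
Reactants: 8 (E)-7-hydroxy-3,7-dimethyloct-2-enal
Product: 9 (E)-2,6-dimethylnona-6,8-dien-2-ol
Conditions: Ph3PCH3Br, KOt-Bu, THF, 0 °C; then 8, 0 to 23 °C
Reagents that add atoms: methyltriphenylphosphonium bromide, C[P+](c1ccccc1)(c1ccccc1)c1ccccc1.[Br-]
Why: Wittig methylenation with a small excess of the non-stabilised ylide turns the aldehyde into the terminal vinyl group, does not involve the existing E alkene, and tolerates the tertiary alcohol.

**Step 7**
Reactants: 9 (E)-2,6-dimethylnona-6,8-dien-2-ol
Product: 10 (E)-2,6-dimethylnona-6,8-dien-2-yl acetate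
Conditions: Ac2O, DMAP (cat.), pyridine, 40 °C
Reagents that add atoms: acetic anhydride, CC(=O)OC(C)=O
Why: DMAP-catalysed acylation through the N-acetylpyridinium ion is strong enough for a dimethylcarbinol and basic enough to leave the acid-sensitive diene intact, and placing the acetate here avoids any later choice between phenol and tertiary alcohol.

**Step 8**
Reactants: 4 5-[(3,3-dichloroprop-2-en-1-yl)oxy]-4-hydroxy-6-methoxyisobenzofuran-1(3H)-one; 10 (E)-2,6-dimethylnona-6,8-dien-2-yl acetate
Product: 13 farnesylemefuranone F, via homoallyl-9-BBN borane 11 (not isolated), via (Z)-chloroalkene 12 (not isolated)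
Conditions: (a) 10 (1.4 equiv), 9-BBN-H (1.3 equiv), THF, 0 to 23 °C; (b) add 4, Pd2(dba)3, XantPhos, K3PO4, KF, THF, 65 °C; (c) add Pd(P(t-Bu)3)2, Zn(CH3)2 (excess), 23 to 45 °C; aqueous NH4Cl
Reagents that add atoms: dimethylzinc, C[Zn]C
Why: 9-BBN-H adds in a concerted, radical-free manner to the only unhindered C=C of 10, the terminal vinyl group of the 1,3-diene, placing boron on the terminal carbon (the future C4) and leaving the 6E alkene and the tertiary acetate untouched, which gives 11. Zerovalent palladium bearing the wide-bite-angle ligand XantPhos then inserts into the C3–Cl bond of 4 that is trans to C1, the phosphate- or fluoride-activated borate of 11 transmetallates, and reductive elimination forms C3–C4 to give 12, whose remaining C–Cl bond, cis to C1 and now flanked by two carbon chains, is inert to this catalyst so that coupling stops after one event. Addition of Pd(P(t-Bu)3)2 and Zn(CH3)2 opens that second C–Cl bond, and a Negishi methylation with retention of configuration completes the trisubstituted alkene in the same flask. The closest known reaction types are the trans-selective Suzuki–Miyaura monoalkylation of unactivated 1,1-dichloro-1-alkenes with B-alkyl-9-BBN reagents and the stereoretentive methylation of the resulting (Z)-chloroalkenes with methylzinc reagents, which have also been run as one-pot sequences to trisubstituted alkenes. No ring is closed and no stereocentre is made; the one stereoelement set is the 2E geometry, controlled by the lone C1H2OAr substituent on C2 that differentiates the two chlorides, while the 6E geometry is carried through because no homoallyl radical, which could close reversibly to a cyclopropylcarbinyl radical, is ever formed. The step needs C–Cl insertion to outrun ionisation of the allyl aryl ether and needs the free 4-OH, the lactone and the acetate to survive: under K3PO4 the phenol is a phenoxide, which makes the neighbouring aryloxide a very poor leaving group, and none of borane, phosphate or organozinc attacks a lactone or a hindered tertiary acetate at these temperatures.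

**Compound list**
1 | methyl 3,4-dihydroxy-5-methoxybenzoate | COC(=O)c1cc(O)c(O)c(OC)c1 | starting material
2 | 1,1,3-trichloroprop-1-ene | ClCC=C(Cl)Cl | starting material
3 | methyl 4-[(3,3-dichloroprop-2-en-1-yl)oxy]-3-hydroxy-5-methoxybenzoate | COC(=O)c1cc(O)c(OCC=C(Cl)Cl)c(OC)c1 | intermediate
4 | 5-[(3,3-dichloroprop-2-en-1-yl)oxy]-4-hydroxy-6-methoxyisobenzofuran-1(3H)-one | COc1cc2c(c(O)c1OCC=C(Cl)Cl)COC2=O | intermediate
5 | geranyl acetate, (E)-3,7-dimethylocta-2,6-dien-1-yl acetate | CC(C)=CCC/C(C)=C/COC(C)=O | starting material
6 | (E)-6,7-epoxy-3,7-dimethyloct-2-en-1-yl acetate (racemic at the epoxide CH) | CC(=O)OC/C=C(\C)CCC1OC1(C)C | intermediate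
7 | (E)-3,7-dimethyloct-2-ene-1,7-diol | OC/C=C(\C)CCCC(C)(C)O | intermediate
8 | (E)-7-hydroxy-3,7-dimethyloct-2-enal | O=C/C=C(\C)CCCC(C)(C)O | intermediate
9 | (E)-2,6-dimethylnona-6,8-dien-2-ol | C=C/C=C(\C)CCCC(C)(C)O | intermediate
10 | (E)-2,6-dimethylnona-6,8-dien-2-yl acetate | C=C/C=C(\C)CCCC(C)(C)OC(C)=O | intermediate
11 | (E)-9-(9-borabicyclo[3.3.1]nonan-9-yl)-2,6-dimethylnon-6-en-2-yl acetate | CC(=O)OC(C)(C)CCC/C(C)=C/CCB1C2CCCC1CCC2 | intermediate
12 | 5-{[(2Z,6E)-11-acetoxy-3-chloro-7,11-dimethyldodeca-2,6-dien-1-yl]oxy}-4-hydroxy-6-methoxyisobenzofuran-1(3H)-one | COc1cc2c(c(O)c1OC/C=C(\Cl)CC/C=C(\C)CCCC(C)(C)OC(C)=O)COC2=O | intermediate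
13 | farnesylemefuranone F, 5-{[(2E,6E)-11-acetoxy-3,7,11-trimethyldodeca-2,6-dien-1-yl]oxy}-4-hydroxy-6-methoxyisobenzofuran-1(3H)-one | COc1cc2c(c(O)c1OC/C=C(\C)CC/C=C(\C)CCCC(C)(C)OC(C)=O)COC2=O | target

Total step count: 8
Longest linear sequence: 6 steps (steps 3 to 8, from geranyl acetate)

**Steps most likely to fail**

Step 8. Control over which C–Cl bond reacts, and how often, may be lost, leading to double alkylation or a methylation that lags behind. Zerovalent palladium may ionise the allyl aryl ether at 65 °C, and the homoallyl-palladium species may undergo β-hydride elimination. The fallback sets out from 1 and 10 and returns at 13.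
- Commercial but-2-yn-1-ol is hydrozirconated with excess Cp2Zr(H)Cl (syn addition, zirconium settling on the methyl-bearing carbon) and iodinated to (E)-3-iodobut-2-en-1-ol F1.
- Mitsunobu etherification (PPh3, DIAD, THF, 0 °C) of the more acidic 4-OH of 1 with F1 gives methyl 3-hydroxy-4-{[(E)-3-iodobut-2-en-1-yl]oxy}-5-methoxybenzoate F2.
- The conditions of step 2 close ring B to 4-hydroxy-5-{[(E)-3-iodobut-2-en-1-yl]oxy}-6-methoxyisobenzofuran-1(3H)-one F3.
- Borane 11, made from 10 as in step 8, is joined to F3 by a B-alkyl Suzuki–Miyaura coupling (PdCl2(dppf), AsPh3, Cs2CO3, DMF/THF/H2O, 23 °C) to give 13.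

In this fallback the methyl group and the geometry are in place before the union. A single C–I insertion at room temperature should leave the allyl aryl ether alone.

Step 2. Hydride transfer from the benzylic magnesium alkoxide to formaldehyde may outrun lactonisation, C–C bond formation at the crowded position between OH and ester may be slow, and the phenol may be methoxymethylated on long heating. The fallback sets out from 3 and returns at 4.
- Phenylboronic acid, paraformaldehyde and catalytic propionic acid in refluxing toluene with water removal tie phenol oxygen and formaldehyde to one boron atom. The CH2O unit is delivered ortho at the alcohol oxidation level, giving methyl 7-[(3,3-dichloroprop-2-en-1-yl)oxy]-6-methoxy-2-phenyl-4H-benzo[d][1,3,2]dioxaborinine-5-carboxylate F4.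
- Exchange with propane-1,3-diol frees the salicyl alcohol, which lactonises with catalytic TsOH to 4.

Step 1. Alkylation may occur at the less acidic 3-OH or at both hydroxyls, and the catechol may be air-oxidised under base. The fallback sets out from 1 and 2 and returns at 3.
- 2 is hydrolysed (aqueous Na2CO3, reflux) to 3,3-dichloroprop-2-en-1-ol F5.
- F5 is condensed with 1 under Mitsunobu conditions (PPh3, DIAD, THF, 0 °C).

Here the alcohol, not the phenol, is activated. No free phenoxide is present, and only the more acidic 4-OH protonates the betaine, so selection rests on acidity under neutral conditions.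

**Further compounds**
F1 | step 8 | (E)-3-iodobut-2-en-1-ol | OC/C=C(\C)I
F2 | step 8 | methyl 3-hydroxy-4-{[(E)-3-iodobut-2-en-1-yl]oxy}-5-methoxybenzoate | COC(=O)c1cc(O)c(OC/C=C(\C)I)c(OC)c1
F3 | step 8 | 4-hydroxy-5-{[(E)-3-iodobut-2-en-1-yl]oxy}-6-methoxyisobenzofuran-1(3H)-one | COc1cc2c(c(O)c1OC/C=C(\C)I)COC2=O
F4 | step 2 | methyl 7-[(3,3-dichloroprop-2-en-1-yl)oxy]-6-methoxy-2-phenyl-4H-benzo[d][1,3,2]dioxaborinine-5-carboxylate | COC(=O)c1cc(OC)c(OCC=C(Cl)Cl)c2OB(c3ccccc3)OCc12
F5 | step 1 | 3,3-dichloroprop-2-en-1-ol | OCC=C(Cl)Cl
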